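All constants come from no measurement; what happens was integrated by code.

For the next run I had to choose the nucleophile charge that just brings the electrophile to the asked conversion, and whether the run needed more time.

electrophile 0.010 M; protic impurity 2.00 mM; time 10 min

    2 nucleophile → homo dimer (k1 = 0.74 L mol⁻¹ s⁻¹)
    electrophile + nucleophile → acid set free + target (k2 = 56 L mol⁻¹ s⁻¹)
    nucleophile + target → over-reaction product (k3 = 8.8 L mol⁻¹ s⁻¹)
    nucleophile + acid set free ⇌ protonated nucleophile, settled at all times (K4 = 2500 L mol⁻¹)
    electrophile + protic impurity → quenched substrate (k5 = 41 L mol⁻¹ s⁻¹)

1. the equivalents of nucleophile at which the part of the electrophile that has reacted at 10 min is just 50%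

- for a step with 2 of a species take k times the square, and two of it per event
- the amount of nucleophile is what is sought; it is there from the start
- run time (flask): 10 min

I wrote a balance on the nucleophile, taking it as the limiting reagent. Reaching 50% meant using 5.00 mM of electrophile. With c(electrophile) at its charge, the protic impurity had a half-life of 1.69 s, far shorter than the run, and its charge was smaller than that of the electrophile, so I counted all 2.00 mM of it as electrophile used without nucleophile. That left 3.00 mM as the nucleophile demand, the electrophile to be used less the protic impurity charged. With c(electrophile) held at 5.00 mM, the half-life of free nucleophile in the target-forming step alone was 2.48 s, also far shorter than the run, so I planned no longer time, although this half-life did not count nucleophile held as protonated nucleophile. As a charge, the demand came to 0.300 equiv, with over-reaction, dimer and the acid set free not reckoned.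

The forecast gave 0.313 equiv, within 0.3 equiv to 0.33 equiv, holding that “protonation only slows it”.

The simulation gave 0.312 equiv, which is 3.12 mM of nucleophile against the demand of 3.00 mM, so the demand came to nearly all of that charge, and that charge is the one for the next run. In this flask, nucleophile went into target 32 times as fast as into over-reaction product at 0.0360 min, a ratio above one, and it was still 11 times as fast at 10.0 min. Electrophile used stood at 50.0% after 2.50 min and at 50.0% after 30.0 min.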